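**Retrosynthetic overview**
1. The C-3 angelate is put on last by mixed-anhydride esterification; the C-9 methyl comes from cuprate addition to a C-9/C-10 enone; the C-11 ketone comes from ozonolysis of an exocyclic methylene.
2. The seven-membered ring is formed last, by reductive opening of a (5S)-epoxide and radical addition of its tertiary carbon to a cyclobutanone (C6–C7 bond). The C5–O bond made by catalyst-controlled epoxidation is the stereodefining key bond and the trigger for this closure.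
3. The cyclobutane and the six-membered ring are formed together, first, by intramolecular vinylketene–alkene [2+2] cycloaddition of an (8S)-8-silyloxy-10,11-epoxyfarnesoic acid.
4. The acyclic chain comes from methyl geranate by allylic C–H oxidation (C–O), catalytic asymmetric allylation and cross-metathesis.

Assumption: commercial methyl geranate is taken as the (2E) isomer; tricyclic compounds are numbered as tricyclo[5.4.0.0(2,8)]undecanes (C-3 angelate, C-5 acetate, C-6 CMe2, C-9 CHMe, C-11 ketone), and the route is a paper proposal that has not been run.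

**Route**

Step 1
Reactants: 1 methyl geranate
Product: 2 methyl (2E,6E)-3,7-dimethyl-8-oxoocta-2,6-dienoate
Conditions: SeO2 (1.1 equiv), 1,4-dioxane, 80 °C
Reagents that add atoms: selenium dioxide, O=[Se]=O
Why: Riley allylic oxidation (ene reaction then [2,3]-sigmatropic shift) attacks only the (E)-methyl of the electron-rich 6,7-alkene and carries it to the enal, installing the oxygen that becomes the C-3 ester oxygen while the conjugated 2,3-alkene stays untouched.

Step 2
Reactants: 2 methyl (2E,6E)-3,7-dimethyl-8-oxoocta-2,6-dienoate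
Product: 3 methyl (2E,6E,8S)-8-hydroxy-3,7-dimethylundeca-2,6,10-trienoate
Conditions: allylSnBu3, (S)-BINOL (20 mol%), Ti(OiPr)4 (10 mol%), 4 Å MS, CH2Cl2, −20 °C; aq. NaHCO3
Reagents that add atoms: allyltributylstannane, C=CC[Sn](CCCC)(CCCC)CCCC
Why: Keck asymmetric allylation adds the allyl group 1,2 to the Si face of the enal under control of the (S)-BINOL titanium catalyst, which sets C-8 as S; the ester and the trisubstituted alkenes are inert.

Step 3
Reactants: 3 methyl (2E,6E,8S)-8-hydroxy-3,7-dimethylundeca-2,6,10-trienoate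
Product: 4 methyl (2E,6E,8S)-8-hydroxy-3,7,11-trimethyldodeca-2,6,10-trienoate
Conditions: 2-methylbut-2-ene (excess), second-generation Grubbs catalyst (3 mol%), CH2Cl2, 40 °C
Reagents that add atoms: 2-methylbut-2-ene, CC=C(C)C
Why: Olefin cross-metathesis of the terminal vinyl group with excess 2-methylbut-2-ene turns allyl into prenyl; the trisubstituted alkenes do not metathesize and no stereocentre is touched.

Step 4
Reactants: 4 methyl (2E,6E,8S)-8-hydroxy-3,7,11-trimethyldodeca-2,6,10-trienoate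
Product: 5 methyl (2E,6E,8S)-8-[(tert-butyldimethylsilyl)oxy]-3,7,11-trimethyldodeca-2,6,10-trienoate
Conditions: TBSCl, imidazole, DMF, rt
Reagents that add atoms: tert-butyldimethylsilyl chloride, CC(C)(C)[Si](C)(C)Cl
Why: Standard silylation of the secondary allylic alcohol; the bulky silyl ether later shields one face of the 6,7-alkene and survives base, radicals, ozone and cuprate.

Step 5
Reactants: 5 methyl (2E,6E,8S)-8-[(tert-butyldimethylsilyl)oxy]-3,7,11-trimethyldodeca-2,6,10-trienoate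
Product: 6 methyl (2E,6E,8S)-8-[(tert-butyldimethylsilyl)oxy]-9-[(2S)-3,3-dimethyloxiran-2-yl]-3,7-dimethylnona-2,6-dienoate
Conditions: ent-Shi ketone (L-fructose-derived, 30 mol%), KHSO5 (as Oxone), K2CO3, Bu4NHSO4, MeCN/dimethoxymethane/aq. Na2B4O7 buffer, 0 °C
Reagents that add atoms: potassium peroxymonosulfate, [K+].[O-]S(=O)(=O)OO
Why: Shi asymmetric epoxidation is selective for the unhindered, most electron-rich 10,11-alkene (the 6,7-alkene is shielded and deactivated by the allylic silyloxy group, the enoate is electron-poor), and the spiro transition state of the L-fructose-derived dioxirane gives the (10S)-epoxide, which fixes the C–O bond and configuration of the future C-5.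

Step 6
Reactants: 6 methyl (2E,6E,8S)-8-[(tert-butyldimethylsilyl)oxy]-9-[(2S)-3,3-dimethyloxiran-2-yl]-3,7-dimethylnona-2,6-dienoate
Product: 7 (2E,6E,8S)-8-[(tert-butyldimethylsilyl)oxy]-9-[(2S)-3,3-dimethyloxiran-2-yl]-3,7-dimethylnona-2,6-dienoic acid
Conditions: LiOH·H2O, THF/MeOH/H2O, 40 °C; then 1 M HCl to pH 5, 0 °C
Reagents that add atoms: lithium hydroxide, [Li+].[OH-]
Why: Saponification of the methyl ester leaves the trisubstituted epoxide and the silyl ether intact as long as the work-up stays at pH 5; no stereocentre is affected.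

Step 7
Reactants: 7 (2E,6E,8S)-8-[(tert-butyldimethylsilyl)oxy]-9-[(2S)-3,3-dimethyloxiran-2-yl]-3,7-dimethylnona-2,6-dienoic acid
Product: 10 (1S,5R,7R)-7-{(1S)-1-[(tert-butyldimethylsilyl)oxy]-2-[(2S)-3,3-dimethyloxiran-2-yl]ethyl}-7-methyl-2-methylidenebicyclo[3.1.1]heptan-6-one, via acid chloride 8 (not isolated), via vinylketene 9 (not isolated)
Conditions: Me2C=C(Cl)NMe2 (Ghosez reagent), CH2Cl2, 0 °C to rt; then slow addition to Et3N (5 equiv), toluene, 110 °C, 0.005 M
Reagents that add atoms: none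
Why: Neutral acid chloride formation and dehydrochlorination at the γ-methyl give a vinylketene that undergoes intramolecular ketene–alkene [2+2] cycloaddition in the bridged sense (acyl carbon to the alkene CH, ketene α-carbon to the more substituted alkene carbon), suprafacially on the (E)-alkene so the methyl ends up syn and the side chain anti to the three-carbon bridge, and on the alkene face anti to the bulky allylic silyloxy group (allylic H eclipsing the vinylic methyl), which sets the three ring stereocentres from C-8.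

Step 8
Reactants: 10 (1S,5R,7R)-7-{(1S)-1-[(tert-butyldimethylsilyl)oxy]-2-[(2S)-3,3-dimethyloxiran-2-yl]ethyl}-7-methyl-2-methylidenebicyclo[3.1.1]heptan-6-one
Product: 11 (3S,5S)-3-[(tert-butyldimethylsilyl)oxy]-2,6,6-trimethyl-11-methylidenetricyclo[5.4.0.0(2,8)]undecane-5,7-diol
Conditions: Cp2TiCl2 (20 mol%), Mn dust (2.5 equiv), 2,4,6-collidine·HCl (3 equiv), THF, 0.01 M, rt
Reagents that add atoms: none
Why: Proposed new method: Cp2TiCl (trivalent titanium, regenerated by Mn) opens the epoxide homolytically at its tertiary carbon, the tertiary β-titanoxy radical adds 7-exo to the titanium-bound cyclobutanone carbonyl, and a second trivalent titanium captures the oxygen as an alkoxide before the strained alkoxy radical can fragment, so the C6–C7 bond and the seven-membered ring form in one step; the side chain sits on the carbonyl-bridge face so bonding is possible only from that face (7-OH ends up syn to the three-carbon bridge) and C-5 keeps the epoxide configuration (5S, anti to the C-3 oxygen); the closest known reaction type is titanocene-mediated reductive epoxide opening with radical cyclization onto aldehydes and ketones to form three- to six-membered carbocycles, and what is new is the seven-membered closure onto a strained cyclobutanone, helped by the short 2.1 Å distance across the cyclobutane that makes the transition state resemble a 6-exo closure.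

Step 9
Reactants: 11 (3S,5S)-3-[(tert-butyldimethylsilyl)oxy]-2,6,6-trimethyl-11-methylidenetricyclo[5.4.0.0(2,8)]undecane-5,7-diol
Product: 12 (3S,5S)-3-[(tert-butyldimethylsilyl)oxy]-7-hydroxy-2,6,6-trimethyl-11-methylidenetricyclo[5.4.0.0(2,8)]undecan-5-yl acetate
Conditions: Ac2O, Et3N, DMAP (cat.), CH2Cl2, rt
Reagents that add atoms: acetic anhydride, CC(=O)OC(C)=O
Why: DMAP-catalysed acetylation takes only the secondary 5-OH because the tertiary cyclobutanol 7-OH is too hindered; no stereocentre changes.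

Step 10
Reactants: 12 (3S,5S)-3-[(tert-butyldimethylsilyl)oxy]-7-hydroxy-2,6,6-trimethyl-11-methylidenetricyclo[5.4.0.0(2,8)]undecan-5-yl acetate
Product: 15 (3S,5S)-3-[(tert-butyldimethylsilyl)oxy]-2,6,6-trimethyl-11-methylidenetricyclo[5.4.0.0(2,8)]undecan-5-yl acetate, via chlorooxalate 13 (not isolated), via thiohydroxamate oxalate 14 (not isolated)
Conditions: (COCl)2, CH2Cl2, rt, evaporate; then sodium 2-thioxopyridin-1(2H)-olate, DMAP (cat.), benzene, rt; then Bu3SnH, AIBN, 80 °C
Reagents that add atoms: none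
Why: Barton–Crich-type deoxygenation of a tertiary alcohol through its mixed oxalate thiohydroxamate: the stannyl radical triggers loss of two CO2 to give the tertiary cyclobutyl radical at C-7, which can take hydrogen from Bu3SnH only on the open face syn to the three-carbon bridge because C-6 is held on the other face by the seven-membered ring, so C-7 gets the target configuration (no β-hydrogen is available for elimination and cationic rearrangement of the skeleton is avoided).

Step 11
Reactants: 15 (3S,5S)-3-[(tert-butyldimethylsilyl)oxy]-2,6,6-trimethyl-11-methylidenetricyclo[5.4.0.0(2,8)]undecan-5-yl acetate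
Product: 16 (3S,5S)-3-[(tert-butyldimethylsilyl)oxy]-2,6,6-trimethyl-11-oxotricyclo[5.4.0.0(2,8)]undecan-5-yl acetate
Conditions: O3, CH2Cl2/MeOH, −78 °C; then Me2S
Reagents that add atoms: ozone, [O-][O+]=O
Why: Ozonolysis with reductive work-up cleaves the only remaining C=C bond (the exocyclic methylene) to the C-11 ketone, which has no epimerizable α-stereocentre.

Step 12
Reactants: 16 (3S,5S)-3-[(tert-butyldimethylsilyl)oxy]-2,6,6-trimethyl-11-oxotricyclo[5.4.0.0(2,8)]undecan-5-yl acetate
Product: 17 (3S,5S)-3-[(tert-butyldimethylsilyl)oxy]-2,6,6-trimethyl-11-oxotricyclo[5.4.0.0(2,8)]undec-9-en-5-yl acetate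
Conditions: IBX (3 equiv), DMSO/toluene 2:1, 75 °C
Reagents that add atoms: none
Why: IBX dehydrogenation of the ketone through its enol can only occur towards C-10 because the other α-carbon is a bridgehead, giving the C-9/C-10 enone.

Step 13
Reactants: 17 (3S,5S)-3-[(tert-butyldimethylsilyl)oxy]-2,6,6-trimethyl-11-oxotricyclo[5.4.0.0(2,8)]undec-9-en-5-yl acetate
Product: 18 (1R,2R,3S,5S,7S,8S,9R)-3-[(tert-butyldimethylsilyl)oxy]-2,6,6,9-tetramethyl-11-oxotricyclo[5.4.0.0(2,8)]undecan-5-yl acetate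
Conditions: Me2CuLi (from CuI and 2 MeLi), Et2O, −78 °C; aq. NH4Cl
Reagents that add atoms: lithium dimethylcuprate, [Li+].C[Cu-]C
Why: Gilman cuprate 1,4-addition delivers methyl to C-9 from the face syn to the hydrogen-bearing cyclobutane carbon C-7 and anti to the methyl-bearing C-2 bridge (the same facial bias as in apoverbenone-type enones), which sets C-9 as R; acetate and silyl ether survive at −78 °C.

Step 14
Reactants: 18 (1R,2R,3S,5S,7S,8S,9R)-3-[(tert-butyldimethylsilyl)oxy]-2,6,6,9-tetramethyl-11-oxotricyclo[5.4.0.0(2,8)]undecan-5-yl acetate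
Product: 19 (1R,2R,3S,5S,7S,8S,9R)-3-hydroxy-2,6,6,9-tetramethyl-11-oxotricyclo[5.4.0.0(2,8)]undecan-5-yl acetate
Conditions: HF·pyridine, THF, 0 °C to rt
Reagents that add atoms: none
Why: Fluoride desilylation under mildly acidic conditions frees the 3-OH without acetate migration; stereocentres are untouched.

Step 15
Reactants: 19 (1R,2R,3S,5S,7S,8S,9R)-3-hydroxy-2,6,6,9-tetramethyl-11-oxotricyclo[5.4.0.0(2,8)]undecan-5-yl acetate; 20 angelic acid
Product: 22 (1R,2R,3S,5S,7S,8S,9R)-5-(acetyloxy)-2,6,6,9-tetramethyl-11-oxotricyclo[5.4.0.0(2,8)]undecan-3-yl (2Z)-2-methylbut-2-enoate, via mixed anhydride 21 (not isolated)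
Conditions: 20, 2,4,6-trichlorobenzoyl chloride, Et3N, toluene, rt; then 19, toluene, 80 °C (no DMAP)
Reagents that add atoms: none
Why: Yamaguchi-type esterification through the mixed 2,4,6-trichlorobenzoic anhydride acylates the hindered secondary alcohol with retention at C-3, and leaving out nucleophilic catalysts avoids Z-to-E isomerization of the angelate to the tiglate.

**Compound list**
1 | methyl geranate, methyl (2E)-3,7-dimethylocta-2,6-dienoate | COC(=O)/C=C(\C)CCC=C(C)C | starting material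
2 | methyl (2E,6E)-3,7-dimethyl-8-oxoocta-2,6-dienoate | COC(=O)/C=C(\C)CC/C=C(\C)C=O | intermediate
3 | methyl (2E,6E,8S)-8-hydroxy-3,7-dimethylundeca-2,6,10-trienoate | COC(=O)/C=C(\C)CC/C=C(\C)[C@@H](O)CC=C | intermediate
4 | methyl (2E,6E,8S)-8-hydroxy-3,7,11-trimethyldodeca-2,6,10-trienoate | COC(=O)/C=C(\C)CC/C=C(\C)[C@@H](O)CC=C(C)C | intermediate
5 | methyl (2E,6E,8S)-8-[(tert-butyldimethylsilyl)oxy]-3,7,11-trimethyldodeca-2,6,10-trienoate | COC(=O)/C=C(\C)CC/C=C(\C)[C@@H](O[Si](C)(C)C(C)(C)C)CC=C(C)C | intermediate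
6 | methyl (2E,6E,8S)-8-[(tert-butyldimethylsilyl)oxy]-9-[(2S)-3,3-dimethyloxiran-2-yl]-3,7-dimethylnona-2,6-dienoate | COC(=O)/C=C(\C)CC/C=C(\C)[C@@H](O[Si](C)(C)C(C)(C)C)C[C@@H]1OC1(C)C | intermediate
7 | (2E,6E,8S)-8-[(tert-butyldimethylsilyl)oxy]-9-[(2S)-3,3-dimethyloxiran-2-yl]-3,7-dimethylnona-2,6-dienoic acid | OC(=O)/C=C(\C)CC/C=C(\C)[C@@H](O[Si](C)(C)C(C)(C)C)C[C@@H]1OC1(C)C | intermediate
8 | acid chloride of 7 | ClC(=O)/C=C(\C)CC/C=C(\C)[C@@H](O[Si](C)(C)C(C)(C)C)C[C@@H]1OC1(C)C | intermediate (not isolated)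
9 | vinylketene, (6E,8S)-8-[(tert-butyldimethylsilyl)oxy]-9-[(2S)-3,3-dimethyloxiran-2-yl]-7-methyl-3-methylidenenona-1,6-dien-1-one | O=C=CC(=C)CC/C=C(\C)[C@@H](O[Si](C)(C)C(C)(C)C)C[C@@H]1OC1(C)C | intermediate (not isolated)
10 | (1S,5R,7R)-7-{(1S)-1-[(tert-butyldimethylsilyl)oxy]-2-[(2S)-3,3-dimethyloxiran-2-yl]ethyl}-7-methyl-2-methylidenebicyclo[3.1.1]heptan-6-one (7-methyl syn to the three-carbon bridge) | O=C1[C@@H]2CCC(=C)[C@H]1[C@]2(C)[C@@H](O[Si](C)(C)C(C)(C)C)C[C@@H]3OC3(C)C | intermediate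
11 | (3S,5S)-3-[(tert-butyldimethylsilyl)oxy]-2,6,6-trimethyl-11-methylidenetricyclo[5.4.0.0(2,8)]undecane-5,7-diol (7-OH syn to the three-carbon bridge; ring fusion as in 22) | CC(C)(C)[Si](C)(C)O[C@H]1C[C@H](O)C(C)(C)[C@@]2(O)[C@@H]3CCC(=C)[C@H]2[C@@]31C | intermediate
12 | 5-acetate of 11 | CC(C)(C)[Si](C)(C)O[C@H]1C[C@H](OC(C)=O)C(C)(C)[C@@]2(O)[C@@H]3CCC(=C)[C@H]2[C@@]31C | intermediate
13 | 7-O-chlorooxalyl derivative of 12 | CC(C)(C)[Si](C)(C)O[C@H]1C[C@H](OC(C)=O)C(C)(C)[C@@]2(OC(=O)C(Cl)=O)[C@@H]3CCC(=C)[C@H]2[C@@]31C | intermediate (not isolated)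
14 | mixed oxalate of 12 with N-hydroxypyridine-2-thione | CC(C)(C)[Si](C)(C)O[C@H]1C[C@H](OC(C)=O)C(C)(C)[C@@]2(OC(=O)C(=O)ON4C=CC=CC4=S)[C@@H]3CCC(=C)[C@H]2[C@@]31C | intermediate (not isolated)
15 | (3S,5S)-3-[(tert-butyldimethylsilyl)oxy]-2,6,6-trimethyl-11-methylidenetricyclo[5.4.0.0(2,8)]undecan-5-yl acetate (ring stereocentres as in 22) | CC(C)(C)[Si](C)(C)O[C@H]1C[C@H](OC(C)=O)C(C)(C)[C@H]2[C@@H]3CCC(=C)[C@H]2[C@@]31C | intermediate
16 | (3S,5S)-3-[(tert-butyldimethylsilyl)oxy]-2,6,6-trimethyl-11-oxotricyclo[5.4.0.0(2,8)]undecan-5-yl acetate | CC(C)(C)[Si](C)(C)O[C@H]1C[C@H](OC(C)=O)C(C)(C)[C@H]2[C@@H]3CCC(=O)[C@H]2[C@@]31C | intermediate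
17 | (3S,5S)-3-[(tert-butyldimethylsilyl)oxy]-2,6,6-trimethyl-11-oxotricyclo[5.4.0.0(2,8)]undec-9-en-5-yl acetate | CC(C)(C)[Si](C)(C)O[C@H]1C[C@H](OC(C)=O)C(C)(C)[C@H]2[C@@H]3C=CC(=O)[C@H]2[C@@]31C | intermediate
18 | (1R,2R,3S,5S,7S,8S,9R)-3-[(tert-butyldimethylsilyl)oxy]-2,6,6,9-tetramethyl-11-oxotricyclo[5.4.0.0(2,8)]undecan-5-yl acetate | CC(C)(C)[Si](C)(C)O[C@H]1C[C@H](OC(C)=O)C(C)(C)[C@H]2[C@@H]3[C@H](C)CC(=O)[C@H]2[C@@]31C | intermediate
19 | (1R,2R,3S,5S,7S,8S,9R)-3-hydroxy-2,6,6,9-tetramethyl-11-oxotricyclo[5.4.0.0(2,8)]undecan-5-yl acetate | O[C@H]1C[C@H](OC(C)=O)C(C)(C)[C@H]2[C@@H]3[C@H](C)CC(=O)[C@H]2[C@@]31C | intermediate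
20 | angelic acid, (2Z)-2-methylbut-2-enoic acid | C/C=C(/C)C(=O)O | starting material
21 | angelic 2,4,6-trichlorobenzoic anhydride | C/C=C(/C)C(=O)OC(=O)c1c(Cl)cc(Cl)cc1Cl | intermediate (not isolated)
22 | (1R,2R,3S,5S,7S,8S,9R)-5-(acetyloxy)-2,6,6,9-tetramethyl-11-oxotricyclo[5.4.0.0(2,8)]undecan-3-yl (2Z)-2-methylbut-2-enoate | C/C=C(/C)C(=O)O[C@H]1C[C@H](OC(C)=O)C(C)(C)[C@H]2[C@@H]3[C@H](C)CC(=O)[C@H]2[C@@]31C | target

**Totals and risks**
Total step count: 15. Longest linear sequence: 15 steps (1 to 22); angelic acid 20 enters in the last step.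

Steps most likely to fail:

Step 8 (the proposed new step). The tertiary radical may lose a β-hydrogen instead of cyclizing. The fallback uses known chemistry, sets out from 10 and returns at 11. The epoxide of 10 is isomerized with Et2Al(TMP) to the (3S)-allylic alcohol F1, which is also the expected by-product of a failed cyclization. Dess–Martin oxidation gives the isopropenyl ketone F2. Stryker reductive aldol cyclization with [(Ph3P)CuH]6 forms the copper enolate regiospecifically at the future C-6 and closes the seven-membered ring onto the cyclobutanone, giving the 7-hydroxy-5-ketone F3. Reduction with (R)-Me-CBS oxazaborolidine and catecholborane (quaternary C-6 as the large group) gives the (5S)-alcohol, which is diol 11.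

Step 7. The facial selectivity of the cycloaddition with respect to the silyloxy-bearing centre may be low or reversed, and the hindered, deactivated alkene may react slowly. The fallback uses the other facial isomer through a different top-bridge strategy, sets out from 7 and returns at 18. The cycloaddition then gives the diastereomeric cycloadduct F4. Because the two bridgehead positions of the bicyclic ketone are interchangeable, F4 maps onto the target with its methylene carbon as the future C-9 methyl. F4 is carried through the conditions of steps 8 to 10 to the diol F5, the acetate F6 and the deoxygenated 9-methylidene acetate F7. RhCl3·3H2O in ethanol isomerizes the exocyclic alkene to the endocyclic alkene F8. Allylic oxidation with CrO3·3,5-dimethylpyrazole gives the C-11 enone F9. Electron-transfer reduction with SmI2 in THF/MeOH, in which the C-9 carbanion is protonated to the more stable epimer with the methyl away from the methyl-bearing bridge, gives 18.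

Step 15. The hindered neopentyl-type alcohol may acylate slowly and the angelate may isomerize. The fallback builds the Z-alkene on the substrate, sets out from 19 and returns at 22. Compound 19 is esterified with 2-(diphenoxyphosphoryl)propanoic acid (EDC, DMAP) to the phosphonate ester F10. Ando-type Z-selective Horner–Wadsworth–Emmons olefination (NaH, THF, −78 °C, acetaldehyde) then gives 22.

**Further compounds**
F1 | step 8 | (1S,5R,7R)-7-[(1S,3S)-1-[(tert-butyldimethylsilyl)oxy]-3-hydroxy-4-methylpent-4-en-1-yl]-7-methyl-2-methylidenebicyclo[3.1.1]heptan-6-one | O=C1[C@@H]2CCC(=C)[C@H]1[C@]2(C)[C@@H](O[Si](C)(C)C(C)(C)C)C[C@H](O)C(C)=C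
F2 | step 8 | (1S,5R,7R)-7-[(1S)-1-[(tert-butyldimethylsilyl)oxy]-4-methyl-3-oxopent-4-en-1-yl]-7-methyl-2-methylidenebicyclo[3.1.1]heptan-6-one | O=C1[C@@H]2CCC(=C)[C@H]1[C@]2(C)[C@@H](O[Si](C)(C)C(C)(C)C)CC(=O)C(C)=C
F3 | step 8 | (3S)-3-[(tert-butyldimethylsilyl)oxy]-7-hydroxy-2,6,6-trimethyl-11-methylidenetricyclo[5.4.0.0(2,8)]undecan-5-one | CC(C)(C)[Si](C)(C)O[C@H]1CC(=O)C(C)(C)[C@@]2(O)[C@@H]3CCC(=C)[C@H]2[C@@]31C
F4 | step 7 | (1R,5S,7S)-7-{(1S)-1-[(tert-butyldimethylsilyl)oxy]-2-[(2S)-3,3-dimethyloxiran-2-yl]ethyl}-7-methyl-2-methylidenebicyclo[3.1.1]heptan-6-one | O=C1[C@@H]2C(=C)CC[C@H]1[C@]2(C)[C@@H](O[Si](C)(C)C(C)(C)C)C[C@@H]3OC3(C)C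
F5 | step 7 | (3S,5S)-3-[(tert-butyldimethylsilyl)oxy]-2,6,6-trimethyl-9-methylidenetricyclo[5.4.0.0(2,8)]undecane-5,7-diol | CC(C)(C)[Si](C)(C)O[C@H]1C[C@H](O)C(C)(C)[C@@]2(O)[C@@H]3C(=C)CC[C@H]2[C@@]31C
F6 | step 7 | (3S,5S)-3-[(tert-butyldimethylsilyl)oxy]-7-hydroxy-2,6,6-trimethyl-9-methylidenetricyclo[5.4.0.0(2,8)]undecan-5-yl acetate | CC(C)(C)[Si](C)(C)O[C@H]1C[C@H](OC(C)=O)C(C)(C)[C@@]2(O)[C@@H]3C(=C)CC[C@H]2[C@@]31C
F7 | step 7 | (3S,5S)-3-[(tert-butyldimethylsilyl)oxy]-2,6,6-trimethyl-9-methylidenetricyclo[5.4.0.0(2,8)]undecan-5-yl acetate | CC(C)(C)[Si](C)(C)O[C@H]1C[C@H](OC(C)=O)C(C)(C)[C@H]2[C@@H]3C(=C)CC[C@H]2[C@@]31C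
F8 | step 7 | (3S,5S)-3-[(tert-butyldimethylsilyl)oxy]-2,6,6,9-tetramethyltricyclo[5.4.0.0(2,8)]undec-9-en-5-yl acetate | CC(C)(C)[Si](C)(C)O[C@H]1C[C@H](OC(C)=O)C(C)(C)[C@H]2[C@@H]3C(C)=CC[C@H]2[C@@]31C
F9 | step 7 | (3S,5S)-3-[(tert-butyldimethylsilyl)oxy]-2,6,6,9-tetramethyl-11-oxotricyclo[5.4.0.0(2,8)]undec-9-en-5-yl acetate | CC(C)(C)[Si](C)(C)O[C@H]1C[C@H](OC(C)=O)C(C)(C)[C@H]2[C@@H]3C(C)=CC(=O)[C@H]2[C@@]31C
F10 | step 15 | (1R,2R,3S,5S,7S,8S,9R)-5-(acetyloxy)-2,6,6,9-tetramethyl-11-oxotricyclo[5.4.0.0(2,8)]undecan-3-yl 2-(diphenoxyphosphoryl)propanoate (both epimers at the phosphonate carbon) | CC(C(=O)O[C@H]1C[C@H](OC(C)=O)C(C)(C)[C@H]2[C@@H]3[C@H](C)CC(=O)[C@H]2[C@@]31C)P(=O)(Oc1ccccc1)Oc1ccccc1
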